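**Plan**

1. Retrosynthesis: take off the acyl groups; replace the only olefin of the ten-membered ring (C5=C6) by a C5H–SO2–C6H2 bridge, giving an eleven-membered cyclic sulfone; open that thiacycle at S–C6; then cut C2–C3 (aldol), C7–O/C6–I (iodolactonisation), C8–C17 (aldol) and C9–C10 ([2,3]-Wittig) back to a cyclohexenol made from (S)-carvone.
2. Forward order: cyclohexene ring (from carvone) → C9/C8/C7 arm with the γ-lactone → C2–C5/C16 arm → eleven-membered sulfide by S-alkylation → sulfone → Ramberg–Bäcklund contraction to the ten-membered (Z)-cycloalkene → lactone re-closure, acylations, desilylation.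
3. Enabling feature: ring C1–C10 has a single C=C (C5=C6) flanked by sp3 C4 and C7, so sulfur can be inserted between C5 and C6 and extruded later. C5 is stereogenic in the thiacycle but trigonal in the target, so both C5 epimers converge on one olefin.
4. Stereochemistry: C14 from (S)-carvone; C1 by alkylation anti to isopropenyl; the C12 epoxide (anti to isopropenyl) is relayed suprafacially to C10, together with C9, in the [2,3]-shift; C8 and C17 by chelation-controlled aldol from C9; C7 by hydroxyl-directed iodolactonisation from C8; C2 by Ipc2B reagent control; C4 by 1,3-anti reduction from C2; the side chain from (R)-3-hydroxybutanoic acid.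

Key step: step 27

Remark: briarane numbering is used (C1–C10 ten-membered ring; C11–C14 rest of the cyclohexene; C15/C20 methyls on C1/C11; C16 = CH2O on C5; C17/C18/C19 = lactone CH/CH3/C=O); compounds 23–36 are carried as C5-epimeric mixtures (C5 written without descriptor), which the key step makes irrelevant.

**Route**

Step 1
Reactants: 1 (S)-(+)-carvone
Product: 2 6-(hydroxymethyl)carvone (CH2OH trans to isopropenyl; C6 = future C1)
Conditions: LDA, THF, −78 °C; HCHO (g), −78 °C; aq. NH4Cl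
Reagents that add atoms: formaldehyde C=O
Why: The kinetic cross-conjugated lithium enolate reacts at C6 with monomeric formaldehyde (aldol hydroxymethylation); the C6 configuration is inconsequential because the centre is re-enolised in step 3.

Step 2
Reactants: 2 6-(hydroxymethyl)carvone
Product: 3 TBS ether of 2
Conditions: TBSCl, imidazole, DMF, 0 °C → rt
Reagents that add atoms: tert-butyldimethylsilyl chloride CC(C)(C)[Si](C)(C)Cl
Why: Standard silylation of the primary alcohol protects the β-hydroxy ketone against retro-aldol cleavage during the next enolisation.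

Step 3
Reactants: 3 TBS ether
Product: 4 6-methyl-6-(TBSOCH2)carvone (Me trans, CH2OTBS cis to isopropenyl)
Conditions: LDA, THF, −78 °C; MeI, DMPU, −78 → −40 °C
Reagents that add atoms: iodomethane CI
Why: Enolate alkylation, in which the tetrasubstituted enolate is methylated on the face anti to the adjacent isopropenyl group, sets the quaternary centre (future C1) with Me trans and CH2OTBS cis to the C14 substituent.

Step 4
Reactants: 4 quaternary enone
Product: 5 α,β-epoxy ketone (oxirane trans to isopropenyl; future C11–C12, β)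
Conditions: 30% H2O2, NaOH (cat.), MeOH, 0 °C
Reagents that add atoms: hydrogen peroxide OO
Why: Weitz–Scheffer nucleophilic epoxidation attacks only the electron-poor enone C=C, and hydroperoxide adds anti to the isopropenyl group as in carvone itself, giving the β-epoxide that later defines C12.

Step 5
Reactants: 5 epoxy ketone
Product: 7 epoxy ketone C14 acetate, via methoxy hydroperoxide 6 (not isolated)
Conditions: O3, CH2Cl2/MeOH, −78 °C; then Ac2O, Et3N, DMAP (cat.), CH2Cl2, 0 → 40 °C
Reagents that add atoms: ozone [O-][O+]=O; methanol CO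
Why: Ozone cleaves the only remaining olefin and the derived α-methoxy hydroperoxide undergoes Criegee rearrangement on acetylation, the secondary carbon migrating to oxygen with retention, so the isopropenyl group becomes the C14 acetate.

Step 6
Reactants: 7 epoxy ketone acetate
Product: 8 cyclohexenol (C12 β-OH, C10=C11 olefin, C14 OAc)
Conditions: N2H4·H2O, AcOH (cat.), MeOH, 0 °C → rt
Reagents that add atoms: none
Why: Wharton transposition, in which the epoxy-ketone hydrazone fragments with loss of N2 to the allylic alcohol; the epoxide C12–O bond is retained (β-OH) and the olefin moves to C10=C11.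

Step 7
Reactants: 8 cyclohexenol; 9 2-bromo-1-(morpholin-4-yl)ethan-1-one
Product: 10 C12 O-(2-morpholino-2-oxoethyl) ether
Conditions: Ag2O, 4 Å MS, CH2Cl2, rt, dark
Reagents that add atoms: none
Why: Silver-oxide-mediated Williamson etherification alkylates the only free hydroxyl under non-basic conditions that leave the acetate untouched and installs the carbanion-stabilising amide for the coming rearrangement.

Step 8
Reactants: 10 ether acetate
Product: 11 C14 alcohol
Conditions: K2CO3 (cat.), MeOH, 0 °C → rt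
Reagents that add atoms: none
Why: Base-catalysed transesterification removes the acetate (no longer β to a ketone, so no retro-aldol path) without touching the tertiary amide or the silyl ether.

Step 9
Reactants: 11 allyloxy-acetamide
Product: 12 α-hydroxy morpholine amide (C9–C10 bond made; C11=C12 olefin; C9 and C10 as in the target)
Conditions: LDA (3 equiv), THF, −78 → −20 °C; aq. NH4Cl
Reagents that add atoms: none
Why: [2,3]-Wittig rearrangement of the amide enolate (C14 alkoxide as spectator) forms C9–C10 suprafacially on the face of the C12–O bond, transferring C12 chirality to C10 and moving the olefin to C11=C12, while the envelope transition state with the enolate exo, away from the C1 quaternary centre, sets C9 with its hydroxyl.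

Step 10
Reactants: 12 diol amide
Product: 13 9,14-bis(PMB) ether
Conditions: NaH, PMBBr, Bu4NI (cat.), DMF, 0 °C → rt
Reagents that add atoms: 4-methoxybenzyl bromide COc1ccc(CBr)cc1
Why: Williamson etherification of both secondary alkoxides gives the PMB ethers that serve as the chelating group at C9 and as a common, oxidatively removable protection for two future acetate sites.

Step 11
Reactants: 13 morpholine amide
Product: 14 C8 vinyl ketone
Conditions: CH2=CHMgBr, THF, −78 → 0 °C; inverse quench into cold 1 M HCl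
Reagents that add atoms: vinylmagnesium bromide C=C[Mg]Br
Why: Acylation of a Grignard reagent by a morpholine amide (Weinreb-type), in which the chelated tetrahedral adduct survives until the acidic quench, delivers a single vinyl group to give the enone.

Step 12
Reactants: 14 vinyl ketone; 15 tert-butyl propanoate
Product: 16 tert-butyl ester aldol adduct (C8 tertiary alcohol bearing vinyl and CH(CH3)CO2tBu)
Conditions: 15, LDA, THF, −78 °C; CeCl3, −78 °C; then 14; aq. NH4Cl
Reagents that add atoms: none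
Why: Chelation-controlled aldol addition of the cerium E(O)-enolate, which adds 1,2 to the enone: the C9-OPMB/C8=O chelate exposes the face anti to C10 and fixes C8, and the closed transition state with the vinyl group equatorial sets C17.

Step 13
Reactants: 16 hydroxy ester
Product: 17 iodolactone (C19–O–C7 γ-lactone, C6 iodide, free C8–OH)
Conditions: I2, NaHCO3, MeCN, 0 °C, dark
Reagents that add atoms: iodine II
Why: Kinetic 5-exo iodolactonisation of the 3-hydroxy-4-pentenoate (tert-butyl lost as isobutene), in which the tertiary hydroxyl directs iodonium formation so that CH2I ends cis to OH and trans to the bulky C9 branch, sets C7 and provides the C6 electrophile.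

Step 14
Reactants: 17 iodolactone TBS ether
Product: 18 C2 primary alcohol
Conditions: HF·pyridine, pyridine, THF, 0 °C → rt
Reagents that add atoms: none
Why: Buffered fluoride cleavage of the primary TBS ether leaves PMB ethers, the lactone and the iodide untouched.

Step 15
Reactants: 18 primary alcohol
Product: 19 C2 aldehyde
Conditions: Dess–Martin periodinane, NaHCO3, CH2Cl2, rt
Reagents that add atoms: none
Why: Dess–Martin oxidation gives the non-enolisable neopentyl aldehyde while the tertiary alcohol is inert.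

Step 16
Reactants: 20 2-[(tert-butyldiphenylsilyl)oxy]acetaldehyde; 21 ethyl vinyl ether
Product: 23 4-(TBDPS-oxy)-3-hydroxybutan-2-one, via ethoxyallyl alcohol adduct 22 (not isolated)
Conditions: 21, t-BuLi, THF, −78 → 0 °C; 20, −78 °C; then 1 M HCl, THF, 0 °C
Reagents that add atoms: water O
Why: 1-Ethoxyvinyllithium acts as an acetyl anion equivalent in 1,2-addition to the aldehyde, and mild acid hydrolysis of the enol ether unveils the α-hydroxy methyl ketone (racemic, which is immaterial).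

Step 17
Reactants: 23 hydroxy ketone
Product: 24 4-(TBDPS-oxy)-3-(TES-oxy)butan-2-one (C3–C4–C5–C16 unit)
Conditions: TESCl, imidazole, CH2Cl2, 0 °C
Reagents that add atoms: chlorotriethylsilane CC[Si](Cl)(CC)CC
Why: Silylation of the secondary alcohol with a group that can later be removed in the presence of the TBDPS ether.

Step 18
Reactants: 19 aldehyde; 24 methyl ketone
Product: 25 β-hydroxy ketone (C2 carbinol as in the target, C4 ketone, C5 OTES, C16 OTBDPS)
Conditions: 24, Ipc2BCl (in the antipode that leads to 25), Et3N, Et2O, 0 °C; then 19, −78 → −20 °C; H2O2, pH 7 buffer, MeOH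
Reagents that add atoms: none
Why: Boron aldol reaction of the kinetic methyl-ketone enolate, in which the isopinocampheyl ligands direct attack on the re face of the neopentyl aldehyde, sets C2 by reagent control.

Step 19
Reactants: 25 β-hydroxy ketone
Product: 26 2,4-anti diol
Conditions: Me4NBH(OAc)3, MeCN/AcOH, −30 °C
Reagents that add atoms: none
Why: Evans–Saksena reduction, in which the C2 hydroxyl binds the acetoxyborohydride and delivers hydride intramolecularly through a chair transition state, gives the 2,4-anti diol and thereby C4.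

Step 20
Reactants: 26 diol
Product: 27 2,4-acetonide
Conditions: 2-methoxypropene, PPTS (cat.), CH2Cl2, 0 °C
Reagents that add atoms: 2-methoxypropene COC(C)=C
Why: Kinetic acetonide formation on the 1,3-diol turns both oxygens into ethers for the later basic step, and the tertiary alcohol does not react.

Step 21
Reactants: 27 acetonide TES ether
Product: 28 C5 alcohol
Conditions: HF·pyridine, pyridine, THF, 0 °C
Reagents that add atoms: none
Why: Buffered HF·pyridine removes the triethylsilyl ether far faster than the primary TBDPS ether and so frees only the C5 hydroxyl.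

Step 22
Reactants: 28 C5 alcohol
Product: 29 C5 thioacetate
Conditions: PPh3, DIAD, AcSH, THF, 0 °C → rt
Reagents that add atoms: thioacetic acid CC(=O)S
Why: Mitsunobu displacement by thioacetic acid installs sulfur at C5 with inversion, the C5 configuration being irrelevant because this centre becomes sp2 in the key step.

Step 23
Reactants: 29 thioacetate iodide
Product: 31 eleven-membered cyclic sulfide, via C5 thiol 30 (not isolated)
Conditions: N2H4·H2O (1.1 equiv), degassed DMF, 0 °C; then slow addition to Cs2CO3, DMF (0.002 M), 40 °C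
Reagents that add atoms: none
Why: Chemoselective hydrazinolysis of the thioester releases the thiol, whose caesium thiolate closes the eleven-membered thiacycle by intramolecular SN2 (11-exo-tet) at the primary C6 iodide under high dilution.

Step 24
Reactants: 31 sulfide lactone
Product: 32 Weinreb amide 7,8-diol
Conditions: MeNH(OMe)·HCl, Me3Al, CH2Cl2, 0 °C → rt; Rochelle salt
Reagents that add atoms: N,O-dimethylhydroxylamine hydrochloride CNOC.Cl
Why: Weinreb aminolysis of the γ-lactone with the dimethylaluminium amide opens the ring so that C7–O is no longer a carboxylate leaving group β to the future sulfonyl carbanion.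

Step 25
Reactants: 32 diol
Product: 33 7,8-bis(TES) ether
Conditions: TESOTf, 2,6-lutidine, CH2Cl2, −78 → 0 °C
Reagents that add atoms: triethylsilyl triflate CC[Si](CC)(CC)OS(=O)(=O)C(F)(F)F
Why: Silyl triflate silylation converts the secondary and the tertiary hydroxyl into ethers, blocking retro-aldol and retro-addition pathways in the basic key step.

Step 26
Reactants: 33 sulfide
Product: 34 eleven-membered cyclic sulfone
Conditions: TPAP (5 mol%), NMO, 4 Å MS, MeCN, rt
Reagents that add atoms: 4-methylmorpholine N-oxide C[N+]1([O-])CCOCC1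
Why: Ley–Griffith conditions oxidise the sulfide to the sulfone without epoxidising the olefin or touching PMB and silyl ethers.

Step 27
Reactants: 34 cyclic sulfone
Product: 37 ten-membered (5Z)-cycloalkene, via C6 bromo sulfone 35 (not isolated), via episulfone 36 (not isolated)
Conditions: CBr2F2, KOH/Al2O3, t-BuOH/CH2Cl2, 0 °C → rt
Reagents that add atoms: none
Why: Ramberg–Bäcklund reaction with in-situ halogenation: base deprotonates α to sulfur, CBr2F2 brominates the carbanion, a second deprotonation at the other α-carbon expels bromide in a 1,3-elimination to the episulfone, and cheletropic loss of SO2 gives the C5=C6 olefin, so the eleven-membered thiacycle contracts to the ten-membered carbocycle. The closest precedent is the Ramberg–Bäcklund ring contraction of macrocyclic sulfones to medium-ring olefins and its use on β-alkoxy sulfones. The only ring closed is the thiirane dioxide (3-exo-tet SN2 by the α-sulfonyl carbanion), which at the same time makes the C5–C6 bond of the ten-membered ring. No new stereocentre is formed: C5 is erased, so both C5 epimers and both bromo epimers of 35 funnel into one product. The step needs the Z geometry (C4 and C7 cis), which should follow because only the cis-fused episulfone can be accommodated in a ten-membered ring trans-fused to the cyclohexene and carrying the dioxane, and the extrusion is stereospecific. It also needs β-elimination and retro-addition to be suppressed, which the substrate secures by carrying every β-oxygen (C4, C7, C16) as an ether and the lactone as an open Weinreb amide.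

Step 28
Reactants: 37 cycloalkene
Product: 38 lactone 2,4-diol (9,14-di-PMB, 16-OTBDPS, free 8-OH)
Conditions: 1 M HCl (aq)/THF, rt
Reagents that add atoms: none
Why: Aqueous acid hydrolyses the acetonide and both TES ethers, and the liberated C7 hydroxyl then displaces N,O-dimethylhydroxylamine from the γ-positioned Weinreb amide to re-form the trans-fused γ-lactone.

Step 29
Reactants: 39 (R)-3-hydroxybutanoic acid
Product: 40 (R)-3-acetoxybutanoic acid
Conditions: Ac2O, pyridine, DMAP (cat.), CH2Cl2, 0 °C → rt; aqueous work-up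
Reagents that add atoms: acetic anhydride CC(=O)OC(C)=O
Why: Acetylation of the secondary alcohol of the commercial (R)-hydroxy acid (any mixed anhydride is hydrolysed on work-up) leaves the stereocentre untouched.

Step 30
Reactants: 38 diol; 40 (R)-3-acetoxybutanoic acid
Product: 41 4-O-[(R)-3-acetoxybutanoyl] ester
Conditions: EDC·HCl, DMAP (cat.), CH2Cl2, −20 → 0 °C
Reagents that add atoms: none
Why: Steglich esterification under kinetic control should acylate the allylic C4 hydroxyl in preference to the neopentyl C2 hydroxyl and the tertiary C8 hydroxyl.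

Step 31
Reactants: 41 bis-PMB ether
Product: 42 2,9,14-triol
Conditions: DDQ, CH2Cl2/pH 7 buffer, 0 °C → rt
Reagents that add atoms: none
Why: Oxidative cleavage of both PMB ethers by DDQ (hydride abstraction, then hydrolysis of the oxocarbenium ion) is orthogonal to the esters, the silyl ether and the olefins.

Step 32
Reactants: 42 triol
Product: 43 2,9,14-triacetate 16-OTBDPS ether
Conditions: Ac2O, pyridine, DMAP, CH2Cl2, rt
Reagents that add atoms: acetic anhydride CC(=O)OC(C)=O
Why: DMAP-catalysed acetylation esterifies the three secondary alcohols (C2, C9, C14) while the hindered tertiary C8 alcohol stays free.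

Step 33
Reactants: 43 silyl ether
Product: 44 CNP0316115.1
Conditions: HF·pyridine, pyridine, THF, 0 °C → rt
Reagents that add atoms: none
Why: Buffered fluoride cleavage of the primary allylic TBDPS ether avoids acyl migration and ester cleavage and releases the C16 alcohol of the target.

**Compound list**

1 | (S)-(+)-carvone | CC(=C)[C@H]1CC=C(C)C(=O)C1 | starting material
2 | 6-(hydroxymethyl)carvone, CH2OH trans to isopropenyl | OC[C@@H]1[C@@H](C(C)=C)CC=C(C)C1=O | intermediate
3 | TBS ether of 2 | CC(C)(C)[Si](C)(C)OC[C@@H]1[C@@H](C(C)=C)CC=C(C)C1=O | intermediate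
4 | 6-methyl-6-(TBSOCH2)carvone, Me trans to isopropenyl | CC(C)(C)[Si](C)(C)OC[C@@]1(C)[C@@H](C(C)=C)CC=C(C)C1=O | intermediate
5 | epoxy ketone, oxirane trans to isopropenyl | CC(C)(C)[Si](C)(C)OC[C@@]1(C)[C@@H](C(C)=C)C[C@@H]2O[C@]2(C)C1=O | intermediate
6 | α-methoxy hydroperoxide from the isopropenyl group | CC(C)(C)[Si](C)(C)OC[C@@]1(C)[C@@H](C(C)(OC)OO)C[C@@H]2O[C@]2(C)C1=O | intermediate
7 | epoxy ketone C14 acetate | CC(C)(C)[Si](C)(C)OC[C@@]1(C)[C@@H](OC(C)=O)C[C@@H]2O[C@]2(C)C1=O | intermediate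
8 | cyclohexenol (C12 β-OH, C10=C11, C14 OAc) | CC(C)(C)[Si](C)(C)OC[C@@]1(C)[C@@H](OC(C)=O)C[C@H](O)C(C)=C1 | intermediate
9 | 2-bromo-1-(morpholin-4-yl)ethan-1-one | BrCC(=O)N1CCOCC1 | starting material
10 | C12 O-(2-morpholino-2-oxoethyl) ether, C14 OAc | CC(C)(C)[Si](C)(C)OC[C@@]1(C)[C@@H](OC(C)=O)C[C@H](OCC(=O)N2CCOCC2)C(C)=C1 | intermediate
11 | C12 ether, C14 alcohol | CC(C)(C)[Si](C)(C)OC[C@@]1(C)[C@@H](O)C[C@H](OCC(=O)N2CCOCC2)C(C)=C1 | intermediate
12 | α-hydroxy morpholine amide (C9 carbinol on C10, C11=C12, free C14 OH) | CC(C)(C)[Si](C)(C)OC[C@@]1(C)[C@@H](O)CC=C(C)[C@@H]1[C@@H](O)C(=O)N1CCOCC1 | intermediate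
13 | 9,14-bis(PMB) ether of 12 | CC(C)(C)[Si](C)(C)OC[C@@]1(C)[C@@H](OCc2ccc(OC)cc2)CC=C(C)[C@@H]1[C@@H](OCc1ccc(OC)cc1)C(=O)N1CCOCC1 | intermediate
14 | C8 vinyl ketone | CC(C)(C)[Si](C)(C)OC[C@@]1(C)[C@@H](OCc2ccc(OC)cc2)CC=C(C)[C@@H]1[C@@H](OCc1ccc(OC)cc1)C(=O)C=C | intermediate
15 | tert-butyl propanoate | CCC(=O)OC(C)(C)C | starting material
16 | aldol adduct, C8 tertiary alcohol with vinyl and CH(CH3)CO2tBu | CC(C)(C)[Si](C)(C)OC[C@@]1(C)[C@@H](OCc2ccc(OC)cc2)CC=C(C)[C@@H]1[C@@H](OCc1ccc(OC)cc1)[C@@](O)(C=C)[C@@H](C)C(=O)OC(C)(C)C | intermediate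
17 | iodolactone (C19–O–C7 lactone, C6 iodide, C2 CH2OTBS) | CC(C)(C)[Si](C)(C)OC[C@@]1(C)[C@@H](OCc2ccc(OC)cc2)CC=C(C)[C@@H]1[C@@H](OCc1ccc(OC)cc1)[C@@]1(O)[C@H](CI)OC(=O)[C@@H]1C | intermediate
18 | iodolactone C2 primary alcohol | OC[C@@]1(C)[C@@H](OCc2ccc(OC)cc2)CC=C(C)[C@@H]1[C@@H](OCc1ccc(OC)cc1)[C@@]1(O)[C@H](CI)OC(=O)[C@@H]1C | intermediate
19 | iodolactone C2 aldehyde | O=C[C@@]1(C)[C@@H](OCc2ccc(OC)cc2)CC=C(C)[C@@H]1[C@@H](OCc1ccc(OC)cc1)[C@@]1(O)[C@H](CI)OC(=O)[C@@H]1C | intermediate
20 | 2-[(tert-butyldiphenylsilyl)oxy]acetaldehyde | O=CCO[Si](c1ccccc1)(c1ccccc1)C(C)(C)C | starting material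
21 | ethyl vinyl ether | C=COCC | starting material
22 | 2-ethoxyallyl alcohol adduct | C=C(OCC)C(O)CO[Si](c1ccccc1)(c1ccccc1)C(C)(C)C | intermediate
23 | 4-(TBDPS-oxy)-3-hydroxybutan-2-one (racemic) | CC(=O)C(O)CO[Si](c1ccccc1)(c1ccccc1)C(C)(C)C | intermediate
24 | 4-(TBDPS-oxy)-3-(TES-oxy)butan-2-one (racemic) | CC(=O)C(O[Si](CC)(CC)CC)CO[Si](c1ccccc1)(c1ccccc1)C(C)(C)C | intermediate
25 | aldol adduct: C2 carbinol, C4 ketone, C5 OTES, C16 OTBDPS | CC(C)(C)[Si](c1ccccc1)(c1ccccc1)OCC(O[Si](CC)(CC)CC)C(=O)C[C@@H](O)[C@@]1(C)[C@@H](OCc2ccc(OC)cc2)CC=C(C)[C@@H]1[C@@H](OCc1ccc(OC)cc1)[C@@]1(O)[C@H](CI)OC(=O)[C@@H]1C | intermediate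
26 | 2,4-anti diol | CC(C)(C)[Si](c1ccccc1)(c1ccccc1)OCC(O[Si](CC)(CC)CC)[C@H](O)C[C@@H](O)[C@@]1(C)[C@@H](OCc2ccc(OC)cc2)CC=C(C)[C@@H]1[C@@H](OCc1ccc(OC)cc1)[C@@]1(O)[C@H](CI)OC(=O)[C@@H]1C | intermediate
27 | 2,4-acetonide, C5 OTES | CC(C)(C)[Si](c1ccccc1)(c1ccccc1)OCC(O[Si](CC)(CC)CC)[C@H]2C[C@@H](OC(C)(C)O2)[C@@]1(C)[C@@H](OCc2ccc(OC)cc2)CC=C(C)[C@@H]1[C@@H](OCc1ccc(OC)cc1)[C@@]1(O)[C@H](CI)OC(=O)[C@@H]1C | intermediate
28 | 2,4-acetonide, C5 alcohol | CC(C)(C)[Si](c1ccccc1)(c1ccccc1)OCC(O)[C@H]2C[C@@H](OC(C)(C)O2)[C@@]1(C)[C@@H](OCc2ccc(OC)cc2)CC=C(C)[C@@H]1[C@@H](OCc1ccc(OC)cc1)[C@@]1(O)[C@H](CI)OC(=O)[C@@H]1C | intermediate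
29 | C5 thioacetate, C6 iodide | CC(C)(C)[Si](c1ccccc1)(c1ccccc1)OCC(SC(C)=O)[C@H]2C[C@@H](OC(C)(C)O2)[C@@]1(C)[C@@H](OCc2ccc(OC)cc2)CC=C(C)[C@@H]1[C@@H](OCc1ccc(OC)cc1)[C@@]1(O)[C@H](CI)OC(=O)[C@@H]1C | intermediate
30 | C5 thiol, C6 iodide | CC(C)(C)[Si](c1ccccc1)(c1ccccc1)OCC(S)[C@H]2C[C@@H](OC(C)(C)O2)[C@@]1(C)[C@@H](OCc2ccc(OC)cc2)CC=C(C)[C@@H]1[C@@H](OCc1ccc(OC)cc1)[C@@]1(O)[C@H](CI)OC(=O)[C@@H]1C | intermediate
31 | eleven-membered cyclic sulfide (S between C5 and C6), lactone intact | CC(C)(C)[Si](c1ccccc1)(c1ccccc1)OCC(S3)[C@H]2C[C@@H](OC(C)(C)O2)[C@@]1(C)[C@@H](OCc2ccc(OC)cc2)CC=C(C)[C@@H]1[C@@H](OCc1ccc(OC)cc1)[C@@]1(O)[C@H](C3)OC(=O)[C@@H]1C | intermediate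
32 | cyclic sulfide, C19 Weinreb amide, 7,8-diol | CC(C)(C)[Si](c1ccccc1)(c1ccccc1)OCC(S3)[C@H]2C[C@@H](OC(C)(C)O2)[C@@]1(C)[C@@H](OCc2ccc(OC)cc2)CC=C(C)[C@@H]1[C@@H](OCc1ccc(OC)cc1)[C@@](O)([C@@H](O)C3)[C@@H](C)C(=O)N(C)OC | intermediate
33 | cyclic sulfide, 7,8-bis(TES) ether | CC(C)(C)[Si](c1ccccc1)(c1ccccc1)OCC(S3)[C@H]2C[C@@H](OC(C)(C)O2)[C@@]1(C)[C@@H](OCc2ccc(OC)cc2)CC=C(C)[C@@H]1[C@@H](OCc1ccc(OC)cc1)[C@@](O[Si](CC)(CC)CC)([C@@H](O[Si](CC)(CC)CC)C3)[C@@H](C)C(=O)N(C)OC | intermediate
34 | eleven-membered cyclic sulfone | CC(C)(C)[Si](c1ccccc1)(c1ccccc1)OCC(S3(=O)=O)[C@H]2C[C@@H](OC(C)(C)O2)[C@@]1(C)[C@@H](OCc2ccc(OC)cc2)CC=C(C)[C@@H]1[C@@H](OCc1ccc(OC)cc1)[C@@](O[Si](CC)(CC)CC)([C@@H](O[Si](CC)(CC)CC)C3)[C@@H](C)C(=O)N(C)OC | intermediate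
35 | C6 α-bromo sulfone | CC(C)(C)[Si](c1ccccc1)(c1ccccc1)OCC(S3(=O)=O)[C@H]2C[C@@H](OC(C)(C)O2)[C@@]1(C)[C@@H](OCc2ccc(OC)cc2)CC=C(C)[C@@H]1[C@@H](OCc1ccc(OC)cc1)[C@@](O[Si](CC)(CC)CC)([C@@H](O[Si](CC)(CC)CC)C3Br)[C@@H](C)C(=O)N(C)OC | intermediate
36 | episulfone (thiirane 1,1-dioxide across C5–C6) | CC(C)(C)[Si](c1ccccc1)(c1ccccc1)OCC3(S4(=O)=O)[C@H]2C[C@@H](OC(C)(C)O2)[C@@]1(C)[C@@H](OCc2ccc(OC)cc2)CC=C(C)[C@@H]1[C@@H](OCc1ccc(OC)cc1)[C@@](O[Si](CC)(CC)CC)([C@@H](O[Si](CC)(CC)CC)C34)[C@@H](C)C(=O)N(C)OC | intermediate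
37 | ten-membered (5Z)-cycloalkene: 2,4-acetonide, 7,8-bis(TES), 9,14-di-PMB, 16-OTBDPS, C19 Weinreb amide | CC1(C)O[C@@H]2C[C@@H](O1)[C@@]3(C)[C@@H](OCc4ccc(OC)cc4)CC=C(C)[C@@H]3[C@@H](OCc3ccc(OC)cc3)[C@@](O[Si](CC)(CC)CC)([C@@H](O[Si](CC)(CC)CC)/C=C\2CO[Si](c2ccccc2)(c2ccccc2)C(C)(C)C)[C@@H](C)C(=O)N(C)OC | intermediate
38 | briarane lactone 2,4-diol (9,14-di-PMB, 16-OTBDPS, 8-OH) | O[C@@H]1C[C@@H](O)[C@@]2(C)[C@@H](OCc3ccc(OC)cc3)CC=C(C)[C@@H]2[C@@H](OCc2ccc(OC)cc2)[C@@]2(O)[C@H](/C=C\1CO[Si](c1ccccc1)(c1ccccc1)C(C)(C)C)OC(=O)[C@@H]2C | intermediate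
39 | (R)-3-hydroxybutanoic acid | C[C@@H](O)CC(=O)O | starting material
40 | (R)-3-acetoxybutanoic acid | CC(=O)O[C@H](C)CC(=O)O | intermediate
41 | 4-O-[(R)-3-acetoxybutanoyl] ester of 38 | CC(=O)O[C@H](C)CC(=O)O[C@@H]1C[C@@H](O)[C@@]2(C)[C@@H](OCc3ccc(OC)cc3)CC=C(C)[C@@H]2[C@@H](OCc2ccc(OC)cc2)[C@@]2(O)[C@H](/C=C\1CO[Si](c1ccccc1)(c1ccccc1)C(C)(C)C)OC(=O)[C@@H]2C | intermediate
42 | 2,9,14-triol 4-ester 16-OTBDPS | CC(=O)O[C@H](C)CC(=O)O[C@@H]1C[C@@H](O)[C@@]2(C)[C@@H](O)CC=C(C)[C@@H]2[C@@H](O)[C@@]2(O)[C@H](/C=C\1CO[Si](c1ccccc1)(c1ccccc1)C(C)(C)C)OC(=O)[C@@H]2C | intermediate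
43 | 2,9,14-triacetate 4-ester 16-OTBDPS | CC(=O)O[C@H](C)CC(=O)O[C@@H]1C[C@@H](OC(C)=O)[C@@]2(C)[C@@H](OC(C)=O)CC=C(C)[C@@H]2[C@@H](OC(C)=O)[C@@]2(O)[C@H](/C=C\1CO[Si](c1ccccc1)(c1ccccc1)C(C)(C)C)OC(=O)[C@@H]2C | intermediate
44 | CNP0316115.1 | CC(=O)O[C@H](C)CC(=O)O[C@@H]1C[C@@H](OC(C)=O)[C@@]2(C)[C@@H](OC(C)=O)CC=C(C)[C@@H]2[C@@H](OC(C)=O)[C@@]2(O)[C@H](/C=C\1CO)OC(=O)[C@@H]2C | target

**Count and risks**

Total: 33 steps. Longest linear sequence: 30 steps from (S)-carvone (steps 1–15, 18–28, 30–33); steps 16–17 and step 29 prepare the two side fragments.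

Steps most likely to fail:

Step 27 (ring contraction). E1cB loss of a β-oxygen from the α-sulfonyl carbanions, or over-bromination, may outrun episulfone formation, and the geometry of the trisubstituted olefin may not be controlled. Fallback by Stevens rearrangement and sulfoxide elimination: starting from 33, S-methylation with MeOTf would give the S-methylsulfonium triflate F1. KOtBu in THF would form the ylide at C6, and a Stevens [1,2]-shift of C5 from sulfur to C6 would contract the ring to the ten-membered carbocyclic C6 methyl sulfide F2. NaIO4 would oxidise this to the C6 methyl sulfoxide F3, whose thermal syn-elimination toward C5–H (toluene, 110 °C) should give 37, where the route resumes at step 28.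

Step 23 (macrocyclisation). Intermolecular S-alkylation and oligomerisation may compete with closure of the strained eleven-membered ring, and the iodide may be lost by elimination. Fallback by a larger ring followed by sulfur extrusion: starting from 29, KSAc in DMF would displace the iodide to give the C5,C6-bis(thioacetate) F4. Methanolysis (K2CO3, MeOH) and iodine oxidation at high dilution would close the more easily formed twelve-membered cyclic disulfide F5. P(NEt2)3 would then extrude one sulfur to return the cyclic sulfide 31.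

Step 12 (ketone aldol). Conjugate addition to the vinyl ketone may compete with 1,2-addition, and facial or simple diastereoselection at C8/C17 may erode. Fallback through an ynone, which cannot divert to a stable 1,4-adduct as easily and is sterically more differentiated: starting from 13, lithium (trimethylsilyl)acetylide would give the TMS-ynone F6. The same cerium enolate of 15 would add to give the TMS-alkynyl aldol adduct F7. AgNO3/2,6-lutidine in aqueous acetone would remove silicon to give the terminal alkynyl carbinol F8, and Lindlar semi-hydrogenation would deliver 16.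

Further compounds
F1 | step 27 | S-methylsulfonium triflate of 33 | CC(C)(C)[Si](c1ccccc1)(c1ccccc1)OCC([S+]3C)[C@H]2C[C@@H](OC(C)(C)O2)[C@@]1(C)[C@@H](OCc2ccc(OC)cc2)CC=C(C)[C@@H]1[C@@H](OCc1ccc(OC)cc1)[C@@](O[Si](CC)(CC)CC)([C@@H](O[Si](CC)(CC)CC)C3)[C@@H](C)C(=O)N(C)OC.[O-]S(=O)(=O)C(F)(F)F
F2 | step 27 | ten-membered carbocycle with C5–C6 single bond and SMe at C6 | CC(C)(C)[Si](c1ccccc1)(c1ccccc1)OCC3[C@H]2C[C@@H](OC(C)(C)O2)[C@@]1(C)[C@@H](OCc2ccc(OC)cc2)CC=C(C)[C@@H]1[C@@H](OCc1ccc(OC)cc1)[C@@](O[Si](CC)(CC)CC)([C@@H](O[Si](CC)(CC)CC)C3SC)[C@@H](C)C(=O)N(C)OC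
F3 | step 27 | C6 methyl sulfoxide of F2 | CC(C)(C)[Si](c1ccccc1)(c1ccccc1)OCC3[C@H]2C[C@@H](OC(C)(C)O2)[C@@]1(C)[C@@H](OCc2ccc(OC)cc2)CC=C(C)[C@@H]1[C@@H](OCc1ccc(OC)cc1)[C@@](O[Si](CC)(CC)CC)([C@@H](O[Si](CC)(CC)CC)C3S(C)=O)[C@@H](C)C(=O)N(C)OC
F4 | step 23 | C5,C6-bis(thioacetate) | CC(C)(C)[Si](c1ccccc1)(c1ccccc1)OCC(SC(C)=O)[C@H]2C[C@@H](OC(C)(C)O2)[C@@]1(C)[C@@H](OCc2ccc(OC)cc2)CC=C(C)[C@@H]1[C@@H](OCc1ccc(OC)cc1)[C@@]1(O)[C@H](CSC(C)=O)OC(=O)[C@@H]1C
F5 | step 23 | twelve-membered cyclic disulfide (C5–S–S–C6) | CC(C)(C)[Si](c1ccccc1)(c1ccccc1)OCC(S3)[C@H]2C[C@@H](OC(C)(C)O2)[C@@]1(C)[C@@H](OCc2ccc(OC)cc2)CC=C(C)[C@@H]1[C@@H](OCc1ccc(OC)cc1)[C@@]1(O)[C@H](CS3)OC(=O)[C@@H]1C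
F6 | step 12 | C8 (trimethylsilyl)ethynyl ketone | CC(C)(C)[Si](C)(C)OC[C@@]1(C)[C@@H](OCc2ccc(OC)cc2)CC=C(C)[C@@H]1[C@@H](OCc1ccc(OC)cc1)C(=O)C#C[Si](C)(C)C
F7 | step 12 | TMS-alkynyl aldol adduct | CC(C)(C)[Si](C)(C)OC[C@@]1(C)[C@@H](OCc2ccc(OC)cc2)CC=C(C)[C@@H]1[C@@H](OCc1ccc(OC)cc1)[C@@](O)(C#C[Si](C)(C)C)[C@@H](C)C(=O)OC(C)(C)C
F8 | step 12 | terminal alkynyl carbinol | CC(C)(C)[Si](C)(C)OC[C@@]1(C)[C@@H](OCc2ccc(OC)cc2)CC=C(C)[C@@H]1[C@@H](OCc1ccc(OC)cc1)[C@@](O)(C#C)[C@@H](C)C(=O)OC(C)(C)C
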